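**Retrosynthetic overview**

1. Last bond set: a perezone-type (5+2) cycloaddition joins hydroxy-para-quinone 33 (five-carbon unit C8–C9–C11–C12–C13 of ring C) to the C14=C15 vinyl group of triene acid 23 and forms the bicyclo[3.2.1]octenedione with its three new stereocenters.
2. Acid 23: the C12–C16 diene comes from alkyne hydrozirconation/vinylation; C11 and the 8(17)-methylene from carbonylation and deconjugation of an enol triflate; ring B is (R)-carvone, whose C5 is the only bought stereocenter of this half (C10, C4 and C9 are relayed from it).
3. Enabling feature: in ring A (C1, C2, C3, C4, C5, C10) the quaternary C4 carries methyl C19 and a one-carbon carbonyl substituent C18 next to the C3 methylene, which is the product pattern of an epoxide-to-aldehyde 1,2-shift. Ring A is therefore built as a seven-membered ring (C10–C1–C2–C3–Cx–C4–C5) by metathesis and contracted, the extra ring atom Cx leaving the ring as C18.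
4. Quinone 33: (+)-sugiol, Wolff contraction of ring B (C7 extruded as the formyl carbon), then oxidation of ring C to the 12-hydroxy-11,14-quinone.
5. Ring order: labdane ring B (bought) → seven-membered ring → ring A; abietane rings A and C (bought) → five-membered ring B; bicyclo[3.2.1]octene last.

Key step: step 5

Remark and assumption: labdane numbering is used for fragment 1 and abietane numbering for fragment 2, Cx is the ring carbon that ends as C18, and (R)-(−)-carvone and (+)-sugiol are assumed to be purchased enantiopure.

**Fragment 1 (steps 1–15)**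

Step 1
Reactants: 1 (R)-(−)-carvone
Product: 3 trans-6-methylcarvone, via lithium enolate of carvone 2 (not isolated)
Conditions: LiN(i-Pr)2, THF, −78 °C; MeI, −78 → 0 °C
Reagents that add atoms: iodomethane, CI
Why: Kinetic α′-deprotonation gives the cross-conjugated lithium enolate and SN2 enolate alkylation introduces C20, mainly anti to the isopropenyl group; the configuration at this carbon (future C10) is erased again in step 2.

Step 2
Reactants: 3 trans-6-methylcarvone, 4 5-iodopent-1-ene
Product: 6 6-methyl-6-(pent-4-enyl)carvone (pentenyl trans to isopropenyl), via lithium enolate of 6-methylcarvone 5 (not isolated)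
Conditions: LiN(i-Pr)2, THF, −78 °C; 4, DMPU, −78 °C → rt
Reagents that add atoms: none
Why: Enolate alkylation of the tetrasubstituted enolate creates quaternary C10; the iodide is attacked from the face anti to the neighbouring isopropenyl group at C5, so the pentenyl chain (C1–C3, Cx) ends trans and the methyl cis to it, the relation that later becomes 5α-H/10β-CH3.

Step 3
Reactants: 6 6-methyl-6-(pent-4-enyl)carvone
Product: 7 trans-fused bicyclo[5.4.0]undecadienone (seven-membered ring with C4=Cx alkene)
Conditions: second-generation Grubbs catalyst (5 mol%), CH2Cl2 (dilute), 40 °C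
Reagents that add atoms: none
Why: Ring-closing olefin metathesis between the isopropenyl and the terminal vinyl group closes the seven-membered ring with a trisubstituted C4=Cx alkene, the conjugated enone alkene being inert; no stereocenter is formed.

Step 4
Reactants: 7 bicyclic dienone
Product: 8 α-epoxide of the C4=Cx alkene
Conditions: mCPBA, NaHCO3, CH2Cl2, 0 °C
Reagents that add atoms: 3-chloroperoxybenzoic acid, OOC(=O)c1cccc(Cl)c1
Why: Prilezhaev epoxidation is selective for the electron-rich trisubstituted alkene over the enone, and the peracid should attack the α-face, anti to the angular C10 β-methyl, which fixes both epoxide carbons.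

Step 5
Reactants: 8 α-epoxide
Product: 9 ring-contracted keto aldehyde (4β-CH3, 4α-CHO)
Conditions: MeAl(OAr)2 (Ar = 4-bromo-2,6-di-tert-butylphenyl; 0.2 equiv), CH2Cl2, −78 → −20 °C
Reagents that add atoms: none
Why: The bulky aluminium Lewis acid binds the epoxide oxygen and the C4–O bond ionizes toward the tertiary, methyl-bearing C4 while the ring bond Cx–C3, anti to the breaking C–O bond, migrates to C4, so that Cx is pushed out of the ring as the aldehyde carbon C18 (Meinwald-type epoxide-to-aldehyde semipinacol rearrangement). The closest known reaction type is the MeAl(OAr)2- or BF3-mediated ring contraction of 1-methylcycloalkene oxides to 1-methylcycloalkanecarbaldehydes. Ring A (C1, C2, C3, C4, C5, C10) is closed by a suprafacial 1,2-alkyl shift that turns the seven-membered ring into the six-membered one, not by a cyclization. The only new stereocenter, quaternary C4, is controlled by the epoxide configuration: C3 enters anti to the departing α-oxygen (inversion at C4), which should put C19 axial (β) and C18 equatorial (α), the arrangement that methylation of a C4 ester enolate would not give. The step needs ionization at C4 and not at Cx, secured by the tertiary versus secondary cation, and alkyl shift instead of hydride shift to the seven-membered ketone, secured by the hindered aluminium reagent that favours the aldehyde pathway and by the strain released in the 7-to-6 contraction. The enone of ring B is electron-poor and hindered at oxygen and should stay untouched.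

Step 6
Reactants: 9 keto aldehyde
Product: 10 keto acid (C18 acid)
Conditions: NaClO2, NaH2PO4, 2-methylbut-2-ene, t-BuOH/H2O, rt
Reagents that add atoms: sodium chlorite, [Na+].[O-]Cl=O
Why: Pinnick oxidation turns the hindered aldehyde into the acid without affecting the enone; quaternary C4 cannot epimerize.

Step 7
Reactants: 10 keto acid
Product: 11 keto methyl ester
Conditions: MeI, K2CO3, DMF, rt
Reagents that add atoms: iodomethane, CI
Why: SN2 esterification of the carboxylate with iodomethane protects the hindered acid; no stereocenter is touched.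

Step 8
Reactants: 11 keto methyl ester
Product: 13 C9 enol triflate, via lithium C9-enolate 12 (not isolated)
Conditions: LiBH(s-Bu)3, THF, −78 °C; PhNTf2, −78 → 0 °C
Reagents that add atoms: N-phenylbis(trifluoromethanesulfonimide), FC(F)(F)S(=O)(=O)N(c1ccccc1)S(=O)(=O)C(F)(F)F
Why: Conjugate hydride reduction by the hindered borohydride (1,2-attack at C9 is blocked by quaternary C10) gives the C9/C8 enolate regiospecifically, and O-sulfonylation with PhNTf2 gives the enol triflate; no stereocenter is formed.

Step 9
Reactants: 13 enol triflate
Product: 14 conjugated diester (C11 ester on C9, 8(9)-ene)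
Conditions: CO (1 atm), MeOH, Pd(OAc)2 (5 mol%), Ph2P(CH2)3PPh2, Et3N, DMF, 60 °C
Reagents that add atoms: carbon monoxide, [C-]#[O+]; methanol, CO
Why: Palladium-catalysed methoxycarbonylation of the vinyl triflate (oxidative addition to zerovalent palladium, CO insertion, methanolysis) attaches C11 as a conjugated ester.

Step 10
Reactants: 14 conjugated diester
Product: 16 deconjugated diester (8(17)-methylene, 9α-H), via lithium dienolate 15 (not isolated)
Conditions: LiN(i-Pr)2, HMPA, THF, −78 °C; AcOH, −78 °C
Reagents that add atoms: none
Why: Deconjugative protonation of an α,β-unsaturated ester: the amide base removes a proton from the C17 methyl group, which lies cis to the ester, and kinetic α-protonation of the extended enolate at C9 from the α-face (anti to the C10 β-methyl) should give the 8(17)-methylene and the 9α-H stereocenter.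

Step 11
Reactants: 16 deconjugated diester
Product: 17 C11 primary alcohol
Conditions: i-Bu2AlH, CH2Cl2, −78 °C; aqueous KNaC4H4O6
Reagents that add atoms: none
Why: Hydride reduction of an ester to the primary alcohol; the C11 ester on the secondary C9 should react at −78 °C while the C18 ester on quaternary C4 is too hindered.

Step 12
Reactants: 17 C11 alcohol
Product: 18 C11 iodide
Conditions: I2, PPh3, imidazole, CH2Cl2, 0 °C → rt
Reagents that add atoms: iodine, II
Why: Appel-type iodination converts the primary alcohol into the iodide through the alkoxyphosphonium ion without touching the alkene or the ester.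

Step 13
Reactants: 18 C11 iodide
Product: 19 but-2-ynyl compound (C12≡C13–C16)
Conditions: MeC≡CLi, THF/DMPU, 0 °C → rt
Reagents that add atoms: 1-propynyllithium, [Li]C#CC
Why: SN2 alkylation of an alkynyllithium by the primary iodide in a dipolar cosolvent adds C12, C13 and C16; the C18 ester is shielded by the quaternary centre.

Step 14
Reactants: 19 but-2-ynyl compound
Product: 22 methyl (12E)-labda-8(17),12,14-trien-18-oate, via alkenylzirconocene chloride 20 (not isolated), via alkenylzinc chloride 21 (not isolated)
Conditions: Cp2Zr(H)Cl, THF, rt → 50 °C; then ZnCl2, vinyl bromide, Pd(PPh3)4 (5 mol%), THF, rt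
Reagents that add atoms: vinyl bromide, C=CBr
Why: Hydrozirconation adds Zr–H syn across the alkyne with zirconium on the less hindered, methyl-bearing C13, and Negishi coupling (transmetalation to zinc, zerovalent palladium catalysis) with vinyl bromide proceeds with retention, which should give the 12E diene.

Step 15
Reactants: 22 methyl trienoate
Product: 23 (12E)-labda-8(17),12,14-trien-18-oic acid (fragment 1)
Conditions: NaSEt, DMF, 80 °C; then 1 M HCl
Reagents that add atoms: none
Why: SN2 demethylation of the hindered methyl ester by thiolate at the O-methyl carbon frees the acid without alkene isomerization.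

**Fragment 2 (steps 16–21)**

Step 16
Reactants: 24 (+)-sugiol
Product: 27 6-diazosugiol, via dilithium enolate of sugiol 25 (not isolated), via 6-trifluoroacetylsugiol 26 (not isolated)
Conditions: LiN(SiMe3)2, THF, −78 °C; CF3CO2CH2CF3; then MsN3, Et3N, H2O, MeCN, rt
Reagents that add atoms: methanesulfonyl azide, CS(=O)(=O)N=[N+]=[N-]
Why: Detrifluoroacetylative Regitz diazo transfer: Claisen-type trifluoroacetylation of the ketone enolate activates C6, and the sulfonyl azide transfers the diazo group with loss of the trifluoroacetyl group; the phenolate is only transiently acylated.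

Step 17
Reactants: 27 6-diazosugiol
Product: 29 ring-contracted 6α-methyl ester, via aryl ketene 28 (not isolated)
Conditions: hν (Pyrex, > 300 nm), MeOH, rt; then DBU (0.2 equiv), MeOH, 50 °C
Reagents that add atoms: methanol, CO
Why: Photochemical Wolff rearrangement: aryl carbon C8 migrates from C7 to the carbene carbon C6, which contracts ring B to the five-membered ring, and methanol traps the ketene; base equilibration should put the ester on the α-face of C6, away from the C10 and C4 β-methyl groups.

Step 18
Reactants: 29 ring-contracted methyl ester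
Product: 30 phenol primary alcohol
Conditions: LiAlH4, THF, 0 °C → rt
Reagents that add atoms: none
Why: LiAlH4 reduction of the ester gives the primary alcohol, so that C6 is no longer epimerizable during the oxidation of ring C.

Step 19
Reactants: 30 phenol alcohol
Product: 31 11,12-ortho-quinone alcohol
Conditions: (KSO3)2NO, KH2PO4, acetone/H2O, rt
Reagents that add atoms: potassium nitrosodisulfonate, [K+].[K+].[O-]S(=O)(=O)N([O])S(=O)(=O)[O-]
Why: Teuber oxidation: the nitroxyl radical oxidizes the para-blocked phenol at its only free ortho position (C11) to the 11,12-ortho-quinone and leaves the primary alcohol untouched.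

Step 20
Reactants: 31 ortho-quinone alcohol
Product: 32 12-hydroxy-11,14-para-quinone alcohol
Conditions: KOH, MeOH/H2O, O2 (1 atm), 0 °C; then 1 M HCl
Reagents that add atoms: potassium hydroxide, [K+].[OH-]
Why: Conjugate addition of hydroxide to C14, the only unsubstituted β-carbon of the ortho-quinone, followed by aerobic re-oxidation and tautomerization should give the 12-hydroxy-11,14-para-quinone (the regiochemistry known from Thiele–Winter-type additions to ortho-quinones).

Step 21
Reactants: 32 hydroxyquinone alcohol
Product: 33 hydroxyquinone aldehyde (fragment 2)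
Conditions: Dess–Martin periodinane, NaHCO3, CH2Cl2, 0 °C → rt
Reagents that add atoms: none
Why: Dess–Martin oxidation of the primary alcohol gives the aldehyde; C6 should keep the thermodynamically preferred α-formyl configuration.

**Union**

Step 22
Reactants: 23 triene acid (fragment 1), 33 hydroxyquinone aldehyde (fragment 2)
Product: 34 CNP0256710.1 (target)
Conditions: BF3·OEt2 (0.3 equiv), CH2Cl2, −78 → −40 °C
Reagents that add atoms: none
Why: Perezone-type cationic (5+2) cycloaddition: the Lewis acid turns the hydroxyquinone into a 2-oxidopentadienyl cation (C8–C9–C11–C12–C13 of fragment 2), the terminal CH2 (C15 of fragment 1) bonds to C8, the allyl cation so formed is captured at C14 of fragment 1 by the enol carbon C13, and the quinone C14 carbonyl becomes the one-carbon bridge; approach to the α-face of ring C, anti to the angular C10 β-methyl, through a compact endo transition state with the dienyl residue under the C9–C11–C12 bridge should set the three new stereocenters as in the target.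

**Compound list**

1 | (R)-(−)-carvone | CC1=CC[C@@H](C(C)=C)CC1=O | starting material
2 | lithium enolate of carvone (cross-conjugated) | CC1=CC[C@@H](C(C)=C)C=C1O[Li] | intermediate
3 | trans-6-methylcarvone, (5R,6S), methyl trans to isopropenyl | CC1=CC[C@@H](C(C)=C)[C@H](C)C1=O | intermediate
4 | 5-iodopent-1-ene | C=CCCCI | starting material
5 | lithium enolate of 6-methylcarvone (tetrasubstituted) | CC1=CC[C@@H](C(C)=C)C(C)=C1O[Li] | intermediate
6 | 6-methyl-6-(pent-4-enyl)carvone, pentenyl trans and methyl cis to isopropenyl | CC1=CC[C@@H](C(C)=C)[C@](C)(CCCC=C)C1=O | intermediate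
7 | trans-fused bicyclo[5.4.0]undecadienone: seven-membered ring C10–C1–C2–C3–Cx=C4(CH3)–C5, 5α-H, 10β-CH3, ring B with C9=O, 8-CH3, 7-ene | CC1=CC[C@@H]2[C@](C)(CCCC=C2C)C1=O | intermediate
8 | α-epoxide of 7 (oxygen across C4 and Cx, anti to the C10 methyl) | CC1=CC[C@@H]2[C@](C)(CCC[C@H]3O[C@@]23C)C1=O | intermediate
9 | ring-contracted keto aldehyde: trans-decalin, 4β-CH3, 4α-CHO (C18), 5α-H, 10β-CH3, C9=O, 8-CH3, 7-ene | CC1=CC[C@@H]2[C@](C)(CCC[C@@]2(C)C=O)C1=O | intermediate
10 | keto acid (4α-COOH) | CC1=CC[C@@H]2[C@](C)(CCC[C@@]2(C)C(=O)O)C1=O | intermediate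
11 | keto methyl ester (4α-CO2CH3) | CC1=CC[C@@H]2[C@](C)(CCC[C@@]2(C)C(=O)OC)C1=O | intermediate
12 | lithium C9-enolate (C8=C9) | CC1=C(O[Li])[C@@]2(C)CCC[C@@](C)(C(=O)OC)[C@@H]2CC1 | intermediate
13 | C9 enol triflate (C8=C9, 8-CH3) | CC1=C(OS(=O)(=O)C(F)(F)F)[C@@]2(C)CCC[C@@](C)(C(=O)OC)[C@@H]2CC1 | intermediate
14 | conjugated diester: C11 ester on C9, C8=C9, C18 ester on C4 | CC1=C(C(=O)OC)[C@@]2(C)CCC[C@@](C)(C(=O)OC)[C@@H]2CC1 | intermediate
15 | lithium dienolate (C9=C11 ketene acetal, 8(17)-methylene) | C=C1CC[C@@H]2[C@](C)(CCC[C@@]2(C)C(=O)OC)C1=C(OC)O[Li] | intermediate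
16 | deconjugated diester: 8(17)-methylene, 9α-H, 9β-CO2CH3 | C=C1CC[C@@H]2[C@](C)(CCC[C@@]2(C)C(=O)OC)[C@H]1C(=O)OC | intermediate
17 | C11 primary alcohol (9β-CH2OH), C18 methyl ester | C=C1CC[C@@H]2[C@](C)(CCC[C@@]2(C)C(=O)OC)[C@H]1CO | intermediate
18 | C11 iodide | C=C1CC[C@@H]2[C@](C)(CCC[C@@]2(C)C(=O)OC)[C@H]1CI | intermediate
19 | but-2-ynyl compound (C11–C12≡C13–C16) | C=C1CC[C@@H]2[C@](C)(CCC[C@@]2(C)C(=O)OC)[C@H]1CC#CC | intermediate
20 | alkenylzirconocene chloride (Zr on C13, syn to 12-H) | C=C1CC[C@@H]2[C@](C)(CCC[C@@]2(C)C(=O)OC)[C@H]1C/C=C(\C)[Zr](Cl)(C1C=CC=C1)C1C=CC=C1 | intermediate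
21 | alkenylzinc chloride | C=C1CC[C@@H]2[C@](C)(CCC[C@@]2(C)C(=O)OC)[C@H]1C/C=C(\C)[Zn]Cl | intermediate
22 | methyl (12E)-labda-8(17),12,14-trien-18-oate | C=C1CC[C@@H]2[C@](C)(CCC[C@@]2(C)C(=O)OC)[C@H]1C/C=C(\C)C=C | intermediate
23 | (12E)-labda-8(17),12,14-trien-18-oic acid (4-epimer of trans-communic acid; fragment 1) | C=C1CC[C@@H]2[C@](C)(CCC[C@@]2(C)C(=O)O)[C@H]1C/C=C(\C)C=C | intermediate
24 | (+)-sugiol (12-hydroxyabieta-8,11,13-trien-7-one; 5α-H, 10β-CH3) | CC(C)c1cc2c(cc1O)[C@@]3(C)CCCC(C)(C)[C@@H]3CC2=O | starting material
25 | dilithium enolate of sugiol (phenolate and C6=C7 enolate) | CC(C)c1cc2c(cc1O[Li])[C@@]3(C)CCCC(C)(C)[C@@H]3C=C2O[Li] | intermediate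
26 | 6-trifluoroacetylsugiol (C6 not defined) | CC(C)c1cc2c(cc1O)[C@@]3(C)CCCC(C)(C)[C@@H]3C(C(=O)C(F)(F)F)C2=O | intermediate
27 | 6-diazosugiol | CC(C)c1cc2c(cc1O)[C@@]3(C)CCCC(C)(C)[C@@H]3C(=[N+]=[N-])C2=O | intermediate
28 | aryl ketene (five-membered ring B, C7 as ketene carbon on C6) | CC(C)c1cc2c(cc1O)[C@@]3(C)CCCC(C)(C)[C@@H]3C2=C=O | intermediate
29 | ring-contracted methyl ester: 6-5-6 tricycle (ring B: C5, C6, C8, C9, C10), 6α-CO2CH3, 5α-H, 10β-CH3, 12-OH | CC(C)c1cc2c(cc1O)[C@@]3(C)CCCC(C)(C)[C@@H]3[C@H]2C(=O)OC | intermediate
30 | phenol primary alcohol (6α-CH2OH) | CC(C)c1cc2c(cc1O)[C@@]3(C)CCCC(C)(C)[C@@H]3[C@H]2CO | intermediate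
31 | 11,12-ortho-quinone alcohol | CC(C)C1=CC2=C(C(=O)C1=O)[C@@]3(C)CCCC(C)(C)[C@@H]3[C@H]2CO | intermediate
32 | 12-hydroxy-11,14-para-quinone alcohol | CC(C)C1=C(O)C(=O)C(=C2C1=O)[C@@]3(C)CCCC(C)(C)[C@@H]3[C@H]2CO | intermediate
33 | 12-hydroxy-11,14-para-quinone 6α-carbaldehyde (taiwaniaquinone A type; fragment 2) | CC(C)C1=C(O)C(=O)C(=C2C1=O)[C@@]3(C)CCCC(C)(C)[C@@H]3[C@H]2C=O | intermediate
34 | CNP0256710.1: (5+2) adduct, two-carbon bridge on the α-face of former ring C, dienyl residue endo | C=C1CC[C@@H]2[C@](C)(CCC[C@@]2(C)C(=O)O)[C@H]1C/C=C(\C)[C@@H]1C[C@@]23C(=O)[C@]1(C(C)C)C(=O)C(O)=C2[C@@]1(C)CCCC(C)(C)[C@@H]1[C@H]3C=O | target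

**Totals**

Total step count: 22. Longest linear sequence: 16 steps (steps 1–15 and 22).

**Three steps most likely to fail**

1. Step 5. What may go wrong: hydride shift from Cx competes with migration of the C3–Cx ring bond (no contraction), or ionization to a free C4 cation erodes the stereospecificity at C4. Fallback (Favorskii contraction of the same seven-membered ring): epoxide 8 is isomerized on purpose along the hydride-shift path (LiClO4, toluene, reflux) to the seven-membered ketone F1. Acid-catalysed bromination (pyridinium tribromide, AcOH) then gives the α-bromo ketone F2; the regioisomeric bromide would lead to the same cyclopropanone. NaOMe in MeOH effects the Favorskii rearrangement: the cyclopropanone spanning C3 and C4 should open toward the secondary C3 carbanion and form preferentially on the α-face, away from the C10 methyl. This gives methyl ester 11, where the route is rejoined.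

2. Step 22. What may go wrong: poor facial or endo/exo selectivity on the quinone, competing (4+2) or (2+2) addition, or acid-induced isomerization and oligomerization of the triene. Fallback (chelation-controlled variant with a different quinone partner): aldehyde 33 is O-methylated (MeI, Ag2O, CHCl3) to the 12-methoxy quinone F3. F3 and acid 23 are then combined with TiCl4/Ti(O-i-Pr)4 in CH2Cl2 at −78 °C, the known titanium-promoted (5+2) cycloaddition of 2-methoxy-para-quinones with alkenes. Titanium chelated between the C11 carbonyl and the methoxy group should direct C15 to C8, and after ring closure at C13 the O-methyl group is lost, which gives 34 directly.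

3. Step 20. What may go wrong: under base the ortho-quinone tautomerizes through the benzylic C6–H to a quinone methide and is over-oxidized instead of being hydroxylated cleanly at C14. Fallback (Thiele–Winter acetoxylation): ortho-quinone 31 is treated with Ac2O and BF3·OEt2 to give the 11,12,14-triacetoxy arene O-acetate F4. K2CO3 in MeOH under air removes the four acetyl groups, and the triol oxidizes spontaneously to 32, where the route is rejoined.

**Further compounds**

F1 | step 5 | seven-membered-ring ketone (Cx=O, 4-CH3, C4 not defined) | CC1=CC[C@@H]2[C@](C)(CCCC(=O)C2C)C1=O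
F2 | step 5 | 4-bromo seven-membered-ring ketone (C4 not defined) | CC1=CC[C@@H]2[C@](C)(CCCC(=O)C2(C)Br)C1=O
F3 | step 22 | 12-methoxy-11,14-para-quinone 6α-carbaldehyde | CC(C)C1=C(OC)C(=O)C(=C2C1=O)[C@@]3(C)CCCC(C)(C)[C@@H]3[C@H]2C=O
F4 | step 20 | 11,12,14-triacetoxy arene with 6α-CH2OAc | CC(C)c1c(OC(C)=O)c(OC(C)=O)c(c2c1OC(C)=O)[C@@]3(C)CCCC(C)(C)[C@@H]3[C@H]2COC(C)=O
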